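The lower dihydropyran ring (O1–C2–C3–C4 of the 7-hydroxychroman carried by the central ring) is cut into a 1,4-dipole, the ortho-quinone methide of its resorcinol ring (O1, C4), and a 1,2-dipole, the enolate/acyl pair of the central ring's arylacetic acid (C3, C2). One isothiourea-catalysed formal [4+2] annulation joins the fully built upper 4-arylisoflavan acid to this quinone methide, forming C3–C4 and O1–C2 and setting C3. The precursor acid is itself released when an isochromanone (latent quinone methide plus latent acid) is unzipped to build the upper chroman by a related annulation. Lactone reduction and hydrogenolysis finish.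

Key step: step 12

Assumption: compounds 1, 5, 10 and 17 are taken as commercial, and the facial sense written for each organocatalyst follows the accepted enamine and isothiourea models rather than a tested case on these substrates.

Step 1
Reactants: 1 methyl 2-(3,5-dihydroxyphenyl)acetate
Product: 2 methyl 2-(2-formyl-3,5-dihydroxyphenyl)acetate
Conditions: POCl3, DMF, MeCN, 0 °C to rt; then H2O, 50 °C
Reagents that add atoms: N,N-dimethylformamide, CN(C)C=O; water, O
Why: Vilsmeier–Haack formylation of the resorcinol ring should go ortho to the CH2 side chain and para to one hydroxyl, as with orcinol, rather than at the crowded carbon between the two hydroxyls.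

Step 2
Reactants: 2 methyl 2-(2-formyl-3,5-dihydroxyphenyl)acetate
Product: 3 methyl 2-[5-(benzyloxy)-2-formyl-3-hydroxyphenyl]acetate
Conditions: BnBr, K2CO3, KI (cat.), acetone, 40 °C
Reagents that add atoms: benzyl bromide, BrCc1ccccc1
Why: Williamson ether synthesis should alkylate the hydroxyl para to the formyl group first, because the ortho hydroxyl is held in a hydrogen bond to the aldehyde, as in the 4-O-benzylation of 2,4-dihydroxybenzaldehyde.

Step 3
Reactants: 3 methyl 2-[5-(benzyloxy)-2-formyl-3-hydroxyphenyl]acetate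
Product: 4 methyl 2-[5-(benzyloxy)-2-formyl-3-methoxyphenyl]acetate
Conditions: MeI, K2CO3, DMF, rt
Reagents that add atoms: iodomethane, CI
Why: Williamson methylation of the remaining chelated phenol fixes methoxy ortho and benzyloxy para to the formyl carbon, which is the pattern of the central ring.

Step 4
Reactants: 5 2,6-dimethoxyphenol
Product: 6 2-(benzyloxy)-1,3-dimethoxybenzene
Conditions: BnBr, K2CO3, DMF, 60 °C
Reagents that add atoms: benzyl bromide, BrCc1ccccc1
Why: Williamson ether synthesis protects the hindered phenol as a benzyl ether that is removed only in the last step.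

Step 5
Reactants: 6 2-(benzyloxy)-1,3-dimethoxybenzene
Product: 7 3-(benzyloxy)-2,4-dimethoxybenzaldehyde
Conditions: POCl3, DMF, 80 °C; then aq. NaOAc
Reagents that add atoms: N,N-dimethylformamide, CN(C)C=O; water, O
Why: Vilsmeier–Haack formylation of the 1,2,3-trioxygenated ring should go para to a flanking methoxy group, as with 1,2,3-trimethoxybenzene, because the central benzyloxy group is twisted out of conjugation.

Step 6
Reactants: 7 3-(benzyloxy)-2,4-dimethoxybenzaldehyde
Product: 9 2-[3-(benzyloxy)-2,4-dimethoxyphenyl]acetaldehyde, via enol ether 8 (not isolated)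
Conditions: MeOCH2PPh3Cl, KOtBu, THF, 0 °C to rt; then 2 M HCl, THF, 40 °C
Reagents that add atoms: (methoxymethyl)triphenylphosphonium chloride, COC[P+](c1ccccc1)(c1ccccc1)c1ccccc1.[Cl-]; water, O
Why: Wittig methoxymethylenation followed by hydrolysis of the enol ether is the standard one-carbon homologation of an aryl aldehyde to the arylacetaldehyde, which is used without storage.

Step 7
Reactants: 4 methyl 2-[5-(benzyloxy)-2-formyl-3-methoxyphenyl]acetate; 10 3-(benzyloxy)phenol
Product: 13 6-(benzyloxy)-1-[4-(benzyloxy)-2-hydroxyphenyl]-8-methoxyisochroman-3-one (racemic), via dioxaborin 11 (not isolated), via hydroxy ester 12 (not isolated)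
Conditions: PhB(OH)2, EtCO2H (cat.), toluene, reflux, Dean–Stark; then pinacol, TsOH (cat.), 60 °C
Reagents that add atoms: none
Why: The boronic acid-templated ortho-hydroxyalkylation of a phenol (Nagata reaction) should deliver the aldehyde carbon only to the free ortho position para to the benzyloxy group, and once boron is transferred to pinacol the benzylic hydroxyl lactonises onto the neighbouring methyl ester.

Step 8
Reactants: 13 6-(benzyloxy)-1-[4-(benzyloxy)-2-hydroxyphenyl]-8-methoxyisochroman-3-one; 9 2-[3-(benzyloxy)-2,4-dimethoxyphenyl]acetaldehyde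
Product: 15 2-{5-(benzyloxy)-2-[(3R,4S)-7-(benzyloxy)-3-[3-(benzyloxy)-2,4-dimethoxyphenyl]-2-hydroxychroman-4-yl]-3-methoxyphenyl}acetic acid (C2 anomers), via ortho-quinone methide acid 14 (not isolated)
Conditions: (R)-α,α-diphenylprolinol trimethylsilyl ether (20 mol %), K2CO3, CHCl3, 0 °C to rt; then 1 M HCl
Reagents that add atoms: none
Why: Base should open the lactone by phenoxide-driven loss of the benzylic carboxylate (as in the ring opening of phenolphthalein) to give quinone methide 14, which enters the known aminocatalytic inverse-electron-demand oxa-Diels–Alder reaction with the E-enamine of 9; the catalyst shields one enamine face so that C3 should be R, and the endo approach that gives the 3,4-trans adduct then sets the non-epimerisable C4 as S.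

Step 9
Reactants: 15 2-{5-(benzyloxy)-2-[(3R,4S)-7-(benzyloxy)-3-[3-(benzyloxy)-2,4-dimethoxyphenyl]-2-hydroxychroman-4-yl]-3-methoxyphenyl}acetic acid
Product: 16 2-{5-(benzyloxy)-2-[(3R,4S)-7-(benzyloxy)-3-[3-(benzyloxy)-2,4-dimethoxyphenyl]chroman-4-yl]-3-methoxyphenyl}acetic acid
Conditions: Et3SiH, BF3·OEt2, CH2Cl2, −78 to −20 °C
Reagents that add atoms: none
Why: Ionic hydrogenation of the lactol through its oxocarbenium ion (reductive deoxygenation) gives the cyclic ether, and any C3 epimerisation through the enol ether returns to the favoured 3,4-trans isomer because C4 is fixed.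

Step 10
Reactants: 17 4-(benzyloxy)-2-hydroxybenzaldehyde
Product: 18 5-(benzyloxy)-2-(hydroxymethyl)phenol
Conditions: NaBH4, MeOH–THF, 0 °C
Reagents that add atoms: none
Why: Borohydride reduction of the aldehyde gives the salicyl alcohol without touching the benzyl ether.

Step 11
Reactants: 18 5-(benzyloxy)-2-(hydroxymethyl)phenol
Product: 19 5-(benzyloxy)-2-{[(4-methylphenyl)sulfonyl]methyl}phenol
Conditions: p-TolSO2Na, HCO2H–H2O, rt
Reagents that add atoms: sodium 4-methylbenzenesulfinate, Cc1ccc(cc1)S(=O)[O-].[Na+]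
Why: SN1 substitution through the stabilised 2-hydroxy-4-alkoxybenzyl cation, captured at sulfur by excess sulfinate, should give the crystalline benzylic sulfone that serves as a base-triggered ortho-quinone methide precursor.

Step 12
Reactants: 16 2-{5-(benzyloxy)-2-[(3R,4S)-7-(benzyloxy)-3-[3-(benzyloxy)-2,4-dimethoxyphenyl]chroman-4-yl]-3-methoxyphenyl}acetic acid; 19 5-(benzyloxy)-2-{[(4-methylphenyl)sulfonyl]methyl}phenol
Product: 22 (3R)-7-(benzyloxy)-3-{5-(benzyloxy)-2-[(3R,4S)-7-(benzyloxy)-3-[3-(benzyloxy)-2,4-dimethoxyphenyl]chroman-4-yl]-3-methoxyphenyl}chroman-2-one, via mixed anhydride 20 (not isolated), via ortho-quinone methide 21 (not isolated)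
Conditions: t-BuCOCl, i-Pr2NEt, CH2Cl2, 0 °C; then (2S,3R)-HyperBTM [(2S,3R)-3-isopropyl-2-phenyl-3,4-dihydro-2H-benzo[4,5]thiazolo[3,2-a]pyrimidine] (10 mol %), 19, Cs2CO3, CH2Cl2, −40 to 0 °C
Reagents that add atoms: none
Why: Isothiourea N-acylation by mixed anhydride 20 and deprotonation give a (Z)-ammonium enolate whose carbon adds to the exocyclic CH2 of ortho-quinone methide 21, released from 19 by base with loss of sulfinate, to form C3–C4; the phenoxide born in that addition then attacks the acyl ammonium carbonyl to form O1–C2 and free the catalyst. The closest known reaction type is the isothiourea-catalysed Michael addition–lactonisation of arylacetic acids (C1-ammonium enolate catalysis), which is also the formal [4+2] annulation of ortho-quinone methides with catalyst-bound acyl enolates to 3,4-dihydrocoumarins. The one ring that closes, the lower pyranone ring, closes by 6-exo-trig lactonisation after the intermolecular conjugate addition. C3 is controlled by the catalyst: the 1,5-O···S contact locks the enolate, the C2-phenyl group of (2S,3R)-HyperBTM covers one face, and attack of the CH2 acceptor anti to it should give 3R on the accepted model. The step needs catalyst control over the two remote stereocentres of the upper chroman, C-alkylation of the enolate ahead of O-acylation of phenol 19, and no enolisation of the product. The unhindered CH2 acceptor, the low stationary concentration of 21 (stored as its sulfinate adduct 19) and low temperature with direct use of 22 in step 13 serve these needs.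

Step 13
Reactants: 22 (3R)-7-(benzyloxy)-3-{5-(benzyloxy)-2-[(3R,4S)-7-(benzyloxy)-3-[3-(benzyloxy)-2,4-dimethoxyphenyl]chroman-4-yl]-3-methoxyphenyl}chroman-2-one
Product: 24 (3R,4S)-7-(benzyloxy)-4-{4-(benzyloxy)-2-[(3R)-7-(benzyloxy)chroman-3-yl]-6-methoxyphenyl}-3-[3-(benzyloxy)-2,4-dimethoxyphenyl]chroman, via lactol 23 (not isolated)
Conditions: i-Bu2AlH, CH2Cl2, −78 °C; then Et3SiH, BF3·OEt2, −78 to −30 °C
Reagents that add atoms: none
Why: Partial reduction of the aryl lactone to the lactol and ionic hydrogenation of its oxocarbenium ion in the same flask should give the chroman with the O1–C2 bond intact, the low temperature holding back loss of the C3 proton from the oxocarbenium ion that would scramble C3.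

Step 14
Reactants: 24 (3R,4S)-7-(benzyloxy)-4-{4-(benzyloxy)-2-[(3R)-7-(benzyloxy)chroman-3-yl]-6-methoxyphenyl}-3-[3-(benzyloxy)-2,4-dimethoxyphenyl]chroman
Product: 25 (3R,4S)-3-(3-hydroxy-2,4-dimethoxyphenyl)-4-{4-hydroxy-2-[(3R)-7-hydroxychroman-3-yl]-6-methoxyphenyl}chroman-7-ol
Conditions: H2 (1 atm), Pd/C, EtOAc–MeOH, rt
Reagents that add atoms: none
Why: Hydrogenolysis of the four benzyl ethers should free the four phenols while the chroman C–O bonds and the doubly benzylic C4–H centre stay untouched.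

Compound list
1 | methyl 2-(3,5-dihydroxyphenyl)acetate | COC(=O)Cc1cc(O)cc(O)c1 | starting material
2 | methyl 2-(2-formyl-3,5-dihydroxyphenyl)acetate | COC(=O)Cc1cc(O)cc(O)c1C=O | intermediate
3 | methyl 2-[5-(benzyloxy)-2-formyl-3-hydroxyphenyl]acetate | COC(=O)Cc1cc(OCc2ccccc2)cc(O)c1C=O | intermediate
4 | methyl 2-[5-(benzyloxy)-2-formyl-3-methoxyphenyl]acetate | COC(=O)Cc1cc(OCc2ccccc2)cc(OC)c1C=O | intermediate
5 | 2,6-dimethoxyphenol | COc1cccc(OC)c1O | starting material
6 | 2-(benzyloxy)-1,3-dimethoxybenzene | COc1cccc(OC)c1OCc1ccccc1 | intermediate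
7 | 3-(benzyloxy)-2,4-dimethoxybenzaldehyde | COc1ccc(C=O)c(OC)c1OCc1ccccc1 | intermediate
8 | 2-(benzyloxy)-1,3-dimethoxy-4-(2-methoxyethenyl)benzene (E/Z mixture) | COC=Cc1ccc(OC)c(OCc2ccccc2)c1OC | intermediate
9 | 2-[3-(benzyloxy)-2,4-dimethoxyphenyl]acetaldehyde | COc1ccc(CC=O)c(OC)c1OCc1ccccc1 | intermediate
10 | 3-(benzyloxy)phenol | Oc1cccc(OCc2ccccc2)c1 | starting material
11 | methyl 2-{5-(benzyloxy)-2-[7-(benzyloxy)-2-phenyl-4H-1,3,2-benzodioxaborinin-4-yl]-3-methoxyphenyl}acetate (racemic) | COC(=O)Cc1cc(OCc2ccccc2)cc(OC)c1C1OB(c2ccccc2)Oc2cc(OCc3ccccc3)ccc21 | intermediate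
12 | methyl 2-{5-(benzyloxy)-2-[[4-(benzyloxy)-2-hydroxyphenyl](hydroxy)methyl]-3-methoxyphenyl}acetate (racemic) | COC(=O)Cc1cc(OCc2ccccc2)cc(OC)c1C(O)c1ccc(OCc2ccccc2)cc1O | intermediate
13 | 6-(benzyloxy)-1-[4-(benzyloxy)-2-hydroxyphenyl]-8-methoxyisochroman-3-one (racemic) | O=C1Cc2cc(OCc3ccccc3)cc(OC)c2C(c2ccc(OCc3ccccc3)cc2O)O1 | intermediate
14 | 2-{5-(benzyloxy)-2-[(4-(benzyloxy)-6-oxocyclohexa-2,4-dien-1-ylidene)methyl]-3-methoxyphenyl}acetic acid | OC(=O)Cc1cc(OCc2ccccc2)cc(OC)c1C=C1C=CC(OCc2ccccc2)=CC1=O | intermediate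
15 | 2-{5-(benzyloxy)-2-[(3R,4S)-7-(benzyloxy)-3-[3-(benzyloxy)-2,4-dimethoxyphenyl]-2-hydroxychroman-4-yl]-3-methoxyphenyl}acetic acid (C2 anomers) | COc1ccc([C@@H]2C(O)Oc3cc(OCc4ccccc4)ccc3[C@H]2c2c(OC)cc(OCc3ccccc3)cc2CC(=O)O)c(OC)c1OCc1ccccc1 | intermediate
16 | 2-{5-(benzyloxy)-2-[(3R,4S)-7-(benzyloxy)-3-[3-(benzyloxy)-2,4-dimethoxyphenyl]chroman-4-yl]-3-methoxyphenyl}acetic acid | COc1ccc([C@@H]2COc3cc(OCc4ccccc4)ccc3[C@H]2c2c(OC)cc(OCc3ccccc3)cc2CC(=O)O)c(OC)c1OCc1ccccc1 | intermediate
17 | 4-(benzyloxy)-2-hydroxybenzaldehyde | O=Cc1ccc(OCc2ccccc2)cc1O | starting material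
18 | 5-(benzyloxy)-2-(hydroxymethyl)phenol | OCc1ccc(OCc2ccccc2)cc1O | intermediate
19 | 5-(benzyloxy)-2-{[(4-methylphenyl)sulfonyl]methyl}phenol | Cc1ccc(cc1)S(=O)(=O)Cc1ccc(OCc2ccccc2)cc1O | intermediate
20 | mixed anhydride of acid 16 and 2,2-dimethylpropanoic acid | COc1ccc([C@@H]2COc3cc(OCc4ccccc4)ccc3[C@H]2c2c(OC)cc(OCc3ccccc3)cc2CC(=O)OC(=O)C(C)(C)C)c(OC)c1OCc1ccccc1 | intermediate
21 | 3-(benzyloxy)-6-methylidenecyclohexa-2,4-dien-1-one | C=C1C=CC(OCc2ccccc2)=CC1=O | intermediate
22 | (3R)-7-(benzyloxy)-3-{5-(benzyloxy)-2-[(3R,4S)-7-(benzyloxy)-3-[3-(benzyloxy)-2,4-dimethoxyphenyl]chroman-4-yl]-3-methoxyphenyl}chroman-2-one | COc1ccc([C@@H]2COc3cc(OCc4ccccc4)ccc3[C@H]2c2c(OC)cc(OCc3ccccc3)cc2[C@@H]2C(=O)Oc3cc(OCc4ccccc4)ccc3C2)c(OC)c1OCc1ccccc1 | intermediate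
23 | (3R)-7-(benzyloxy)-3-{5-(benzyloxy)-2-[(3R,4S)-7-(benzyloxy)-3-[3-(benzyloxy)-2,4-dimethoxyphenyl]chroman-4-yl]-3-methoxyphenyl}chroman-2-ol (C2 anomers) | COc1ccc([C@@H]2COc3cc(OCc4ccccc4)ccc3[C@H]2c2c(OC)cc(OCc3ccccc3)cc2[C@@H]2C(O)Oc3cc(OCc4ccccc4)ccc3C2)c(OC)c1OCc1ccccc1 | intermediate
24 | (3R,4S)-7-(benzyloxy)-4-{4-(benzyloxy)-2-[(3R)-7-(benzyloxy)chroman-3-yl]-6-methoxyphenyl}-3-[3-(benzyloxy)-2,4-dimethoxyphenyl]chroman | COc1ccc([C@@H]2COc3cc(OCc4ccccc4)ccc3[C@H]2c2c(OC)cc(OCc3ccccc3)cc2[C@@H]2COc3cc(OCc4ccccc4)ccc3C2)c(OC)c1OCc1ccccc1 | intermediate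
25 | (3R,4S)-3-(3-hydroxy-2,4-dimethoxyphenyl)-4-{4-hydroxy-2-[(3R)-7-hydroxychroman-3-yl]-6-methoxyphenyl}chroman-7-ol | COc1ccc([C@@H]2COc3cc(O)ccc3[C@H]2c2c(OC)cc(O)cc2[C@@H]2COc3cc(O)ccc3C2)c(OC)c1O | target

Total step count: 14. Longest linear sequence: 9 steps (steps 1, 2, 3, 7, 8, 9, 12, 13, 14).

Steps most likely to fail

Step 8. The enamine may add too slowly to the congested, strongly stabilised quinone methide 14, whose methide carbon carries a 2,6-disubstituted aryl group, while aldehyde 9 is consumed by self-aldol condensation. The fallback sets out from lactone 13 and uses the smaller enol ether 8, isolated after the Wittig stage of step 6. A BINOL-derived chiral N-triflyl phosphoramide in toluene at −20 °C ionises the lactone and steers the inverse-electron-demand oxa-Diels–Alder reaction to the 2-methoxychroman acid F1. Et3SiH and BF3·OEt2 then reduce the acetal, and the route is rejoined at acid 16.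

Step 12. The ammonium enolate may form sluggishly beside the bulky ortho substituent, the catalyst may fail to override the substrate's own facial bias, or the α-aryl lactone may lose its C3 configuration by enolisation under the basic conditions. The fallback sets out from acid 16. BH3·SMe2 gives the primary alcohol F2 and Dess–Martin periodinane gives the arylacetaldehyde F3. Enamine catalysis with (R)-α,α-diphenylprolinol trimethylsilyl ether, sulfone 19 and K2CO3 then forms C3–C4 and O1–C2 again in one operation and gives lactol 23 directly, without a lactone stage. Reduction with Et3SiH and BF3·OEt2 as in the second stage of step 13 rejoins the route at 24.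

Step 7. The deactivated, hindered aldehyde 4 may condense incompletely, or the product may ionise and add a second phenol. The fallback sets out from phenol 10. Ortho-selective bromination (NBS, cat. i-Pr2NH, CH2Cl2) gives 5-(benzyloxy)-2-bromophenol F4, and TBSCl with imidazole gives the silyl ether F5. Bromine–lithium exchange (n-BuLi, −78 °C), transmetalation with MgBr2·OEt2 and addition to aldehyde 4 give an alkoxide that lactonises to the silyl-protected isochromanone F6. Bu4NF buffered with AcOH removes the silyl group, and the route is rejoined at lactone 13.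

Further compounds
F1 | step 8 | 2-{5-(benzyloxy)-2-[(3R,4S)-7-(benzyloxy)-3-[3-(benzyloxy)-2,4-dimethoxyphenyl]-2-methoxychroman-4-yl]-3-methoxyphenyl}acetic acid | COc1ccc([C@@H]2C(OC)Oc3cc(OCc4ccccc4)ccc3[C@H]2c2c(OC)cc(OCc3ccccc3)cc2CC(=O)O)c(OC)c1OCc1ccccc1
F2 | step 12 | 2-{5-(benzyloxy)-2-[(3R,4S)-7-(benzyloxy)-3-[3-(benzyloxy)-2,4-dimethoxyphenyl]chroman-4-yl]-3-methoxyphenyl}ethanol | COc1ccc([C@@H]2COc3cc(OCc4ccccc4)ccc3[C@H]2c2c(OC)cc(OCc3ccccc3)cc2CCO)c(OC)c1OCc1ccccc1
F3 | step 12 | 2-{5-(benzyloxy)-2-[(3R,4S)-7-(benzyloxy)-3-[3-(benzyloxy)-2,4-dimethoxyphenyl]chroman-4-yl]-3-methoxyphenyl}acetaldehyde | COc1ccc([C@@H]2COc3cc(OCc4ccccc4)ccc3[C@H]2c2c(OC)cc(OCc3ccccc3)cc2CC=O)c(OC)c1OCc1ccccc1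
F4 | step 7 | 5-(benzyloxy)-2-bromophenol | Oc1cc(OCc2ccccc2)ccc1Br
F5 | step 7 | [5-(benzyloxy)-2-bromophenoxy](tert-butyl)dimethylsilane | CC(C)(C)[Si](C)(C)Oc1cc(OCc2ccccc2)ccc1Br
F6 | step 7 | 6-(benzyloxy)-1-{4-(benzyloxy)-2-[(tert-butyldimethylsilyl)oxy]phenyl}-8-methoxyisochroman-3-one (racemic) | O=C1Cc2cc(OCc3ccccc3)cc(OC)c2C(c2ccc(OCc3ccccc3)cc2O[Si](C)(C)C(C)(C)C)O1
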